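**Retrosynthetic overview**

1. The oxirane is made last, by peracid epoxidation of the macrocyclic (4Z)-allylic alcohol, trans to the 6-OH.
2. The ten-membered carbocycle is closed at C6–C7 by an intramolecular chromium-mediated allylation of a (Z)-enal by a 3-(bromomethyl)butenolide. This step also turns the butenolide into the trans-fused α-methylene lactone and sets C6 and C7.
3. The key step forms C8–C9: a palladium-catalysed enantioselective dearomative γ-allylation of a 2-silyloxyfuran with a branched allylic carbonate, setting C8 and the C1=C10 geometry with the tiglate already in place.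
4. The silyloxyfuran comes from furfural (oxidation, hydroxymethylation, silylation). The carbonate comes from nerol (C1–C6, C15), 2,3-dibromopropene (C9, C10, C14) and tiglic acid.
5. Ring order: five-membered oxygen ring first (from the furan), ten-membered carbocycle second, oxirane third.

Assumption: atom labels C1–C15 follow germacrane numbering (C1–C10 ring, C11–C13 lactone, C14 acyloxymethyl, C15 methyl); the target is the (4S,5R,6S,7S,8S) isomer with C9 and C2 trans across C1=C10, a cis-fused oxirane and an (E)-2-methylbut-2-enoate (tiglate). TBS = tert-butyldimethylsilyl.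

**Route**

Step 1
Reactants: 1 furfural
Product: 4 furan-2(5H)-one, via furan-2-yl formate 2 (not isolated), via furan-2(3H)-one 3 (not isolated)
Conditions: 30 % aq. H2O2, HCO2H, CH2Cl2, reflux; then Et3N (cat.), rt
Reagents that add atoms: hydrogen peroxide, OO
Why: Baeyer–Villiger oxidation of the aldehyde by performic acid formed in situ gives formate 2, which is solvolysed and tautomerises through 3 to the conjugated butenolide 4, so the furan ring becomes the lactone ring (C7, C8, C11, C12).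

Step 2
Reactants: 4 furan-2(5H)-one
Product: 5 3-(hydroxymethyl)furan-2(5H)-one
Conditions: 37 % aq. CH2O, DMAP (0.2 equiv), THF–H2O, rt
Reagents that add atoms: formaldehyde, C=O
Why: Morita–Baylis–Hillman hydroxymethylation (conjugate addition of DMAP, aldol trapping of the enolate by formaldehyde, loss of DMAP) installs C13 at the alcohol oxidation level.

Step 3
Reactants: 5 3-(hydroxymethyl)furan-2(5H)-one
Product: 6 2-[(TBS)oxy]-3-{[(TBS)oxy]methyl}furan
Conditions: TBSOTf (2.2 equiv), Et3N (3 equiv), CH2Cl2, 0 °C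
Reagents that add atoms: tert-butyldimethylsilyl trifluoromethanesulfonate, CC(C)(C)[Si](C)(C)OS(=O)(=O)C(F)(F)F
Why: O-silylation of the alcohol and soft enolisation of the lactone (carbonyl O-silylation, then loss of the acidic C5 proton) give the aromatic 2-silyloxyfuran, a latent γ-nucleophile whose C3 position is blocked.

Step 4
Reactants: 7 nerol
Product: 8 neryl TBS ether
Conditions: TBSCl, imidazole, DMF, rt
Reagents that add atoms: tert-butyldimethylsilyl chloride, CC(C)(C)[Si](C)(C)Cl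
Why: Standard silyl protection of the primary allylic alcohol, which leaves the Z alkene (future C4=C5) untouched.

Step 5
Reactants: 8 neryl TBS ether
Product: 10 (4Z)-6-[(TBS)oxy]-4-methylhex-4-enal, via ozonide 9 (not isolated)
Conditions: O3 (1 equiv, Sudan Red 7B end point), CH2Cl2, −78 °C; then Me2S, −78 °C → rt
Reagents that add atoms: ozone, [O-][O+]=O
Why: Ozonolysis with reductive work-up; the isopropylidene alkene is more electron-rich than the alkene bearing the allylic silyl ether, so one equivalent of ozone cleaves it selectively.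

Step 6
Reactants: 11 tiglic acid; 12 2,3-dibromoprop-1-ene
Product: 13 2-bromoprop-2-en-1-yl (2E)-2-methylbut-2-enoate
Conditions: K2CO3, DMF, rt
Reagents that add atoms: none
Why: Carboxylate SN2 alkylation at the allylic bromide; the vinylic bromide does not react.

Step 7
Reactants: 10 (4Z)-6-[(TBS)oxy]-4-methylhex-4-enal; 13 2-bromoprop-2-en-1-yl (2E)-2-methylbut-2-enoate
Product: 15 racemic (6Z)-8-[(TBS)oxy]-3-hydroxy-6-methyl-2-methylideneoct-6-en-1-yl (2E)-2-methylbut-2-enoate, via alkenylchromium dichloride 14 (not isolated)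
Conditions: CrCl2 (4 equiv), NiCl2 (2 mol %), DMF, rt
Reagents that add atoms: chromium dichloride, Cl[Cr]Cl (its atoms remain only in 14)
Why: Nozaki–Hiyama–Kishi reaction: nickel-catalysed activation of the vinyl bromide and transmetalation give alkenylchromium 14, which adds to the aldehyde in the presence of the ester; the new carbinol centre is racemic and is erased in step 9.

Step 8
Reactants: 15 racemic allylic alcohol
Product: 16 racemic (6Z)-8-[(TBS)oxy]-3-[(methoxycarbonyl)oxy]-6-methyl-2-methylideneoct-6-en-1-yl (2E)-2-methylbut-2-enoate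
Conditions: ClCO2Me, pyridine, DMAP (cat.), CH2Cl2, 0 °C
Reagents that add atoms: methyl chloroformate, COC(=O)Cl
Why: Acylation of the secondary allylic alcohol gives a carbonate that ionises with zerovalent palladium much faster than the tiglate ester.

Step 9
Reactants: 16 racemic allylic methyl carbonate; 6 2-[(TBS)oxy]-3-{[(TBS)oxy]methyl}furan (1.3 equiv)
Product: 17 (2Z,6Z)-8-[(TBS)oxy]-2-{[(2S)-4-{[(TBS)oxy]methyl}-5-oxo-2,5-dihydrofuran-2-yl]methyl}-6-methylocta-2,6-dien-1-yl (2E)-2-methylbut-2-enoate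
Conditions: Pd2(dba)3·CHCl3 (2.5 mol %), trans-N,N′-(cyclohexane-1,2-diyl)bis[2-(diphenylphosphanyl)benzamide] (7.5 mol %, the enantiomer that gives (S)-C8), CH2Cl2, 0 °C → rt
Reagents that add atoms: none
Why: Proposed new method: zerovalent palladium ionises the carbonate to a 2-substituted π-allyl complex whose C2 chain sits syn (giving C9 trans to C2), the liberated methoxide desilylates 6 to an aromatic furanolate, and this attacks the unsubstituted allyl terminus through C5 (C3 is blocked) inside the chiral ligand pocket, so dearomatisation fixes (S)-C8; the closest known reactions are Tsuji–Trost allylation of silyl enol ethers with allyl carbonates and Trost asymmetric allylic alkylation with prochiral enolates.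

Step 10
Reactants: 17 bis-silyl butenolide
Product: 18 (2Z,6Z)-8-hydroxy-2-{[(2S)-4-(hydroxymethyl)-5-oxo-2,5-dihydrofuran-2-yl]methyl}-6-methylocta-2,6-dien-1-yl (2E)-2-methylbut-2-enoate
Conditions: HF·pyridine, pyridine, THF, 0 °C → rt
Reagents that add atoms: none
Why: Fluoride cleavage of both primary silyl ethers under buffered, non-basic conditions that leave the tiglate, the butenolide and the C8 centre (acidic γ-hydrogen) untouched.

Step 11
Reactants: 18 diol
Product: 19 (2Z,6Z)-2-{[(2S)-4-(hydroxymethyl)-5-oxo-2,5-dihydrofuran-2-yl]methyl}-6-methyl-8-oxoocta-2,6-dien-1-yl (2E)-2-methylbut-2-enoate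
Conditions: MnO2 (activated, 15 equiv), CH2Cl2, 0 °C
Reagents that add atoms: none
Why: MnO2 oxidises the electron-rich neryl-type allylic alcohol much faster than the hydroxymethyl group on the electron-poor butenolide and does not isomerise the Z-enal at low temperature.

Step 12
Reactants: 19 hydroxy enal
Product: 21 (2Z,6Z)-2-{[(2S)-4-(bromomethyl)-5-oxo-2,5-dihydrofuran-2-yl]methyl}-6-methyl-8-oxoocta-2,6-dien-1-yl (2E)-2-methylbut-2-enoate, via allylic mesylate 20 (not isolated)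
Conditions: MsCl, iPr2NEt, CH2Cl2, −40 °C; then LiBr, THF, −20 → 0 °C
Reagents that add atoms: lithium bromide, [Li+].[Br-]; methanesulfonyl chloride, CS(=O)(=O)Cl (its atoms remain only in 20)
Why: Mesylation and SN2 displacement by bromide convert the activated allylic alcohol into the allylic bromide under hindered-base, low-temperature conditions that spare the Z-enal and C8.

Step 13
Reactants: 21 bromo enal
Product: 23 [(3aS,4R,5Z,9Z,11aS)-4-hydroxy-6-methyl-3-methylidene-2-oxo-2,3,3a,4,7,8,11,11a-octahydrocyclodeca[b]furan-10-yl]methyl (2E)-2-methylbut-2-enoate, via allylchromium dichloride 22 (not isolated)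
Conditions: CrCl2 (6 equiv), THF, 2 mM (slow addition), rt
Reagents that add atoms: chromium dichloride, Cl[Cr]Cl (its atoms remain only in 22)
Why: Intramolecular Nozaki–Hiyama (Barbier-type) allylation: allylchromium 22 adds through C7 in a chair transition state (ring-locked E-type allyl unit, aldehyde chain equatorial) on the butenolide face opposite the C8–C9 bond, giving the 6,7-anti and 7,8-trans relationships, the exocyclic methylene and the ten-membered ring.

Step 14
Reactants: 23 macrocyclic (4Z)-allylic alcohol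
Product: 24 CNP0116446.1, (4S,5R,6S,7S,8S)-4,5-epoxy-6-hydroxy-14-[(2E)-2-methylbut-2-enoyloxy]germacra-1(10),11(13)-dien-12,8-olide
Conditions: mCPBA (1.05 equiv), NaHCO3, CH2Cl2, −20 → 0 °C
Reagents that add atoms: 3-chloroperoxybenzoic acid, OOC(=O)c1cccc(Cl)c1
Why: Prilezhaev epoxidation: allylic 1,3-strain keeps the C6 hydrogen eclipsed with the cis alkene, so the hydrogen-bonded peracid attacks the peripheral face and gives the epoxide trans (threo) to the 6-OH, i.e. (4S,5R), as cis-cycloalkenols of medium ring size do, while the ester-deactivated C1=C10 alkene and the two electron-poor alkenes react more slowly.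

**Compound list**

1 | furfural (furan-2-carbaldehyde) | O=Cc1ccco1 | starting material
2 | furan-2-yl formate | O=COc1ccco1 | intermediate
3 | furan-2(3H)-one | O=C1CC=CO1 | intermediate
4 | furan-2(5H)-one | O=C1C=CCO1 | intermediate
5 | 3-(hydroxymethyl)furan-2(5H)-one | O=C1OCC=C1CO | intermediate
6 | 2-[(TBS)oxy]-3-{[(TBS)oxy]methyl}furan | CC(C)(C)[Si](C)(C)OCc1ccoc1O[Si](C)(C)C(C)(C)C | intermediate
7 | nerol, (2Z)-3,7-dimethylocta-2,6-dien-1-ol | CC(C)=CCC/C(C)=C\CO | starting material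
8 | tert-butyl{[(2Z)-3,7-dimethylocta-2,6-dien-1-yl]oxy}dimethylsilane | CC(C)=CCC/C(C)=C\CO[Si](C)(C)C(C)(C)C | intermediate
9 | 3-{(3Z)-5-[(TBS)oxy]-3-methylpent-3-en-1-yl}-5,5-dimethyl-1,2,4-trioxolane (ozonide) | CC1(C)OOC(CC/C(C)=C\CO[Si](C)(C)C(C)(C)C)O1 | intermediate
10 | (4Z)-6-[(TBS)oxy]-4-methylhex-4-enal | O=CCC/C(C)=C\CO[Si](C)(C)C(C)(C)C | intermediate
11 | tiglic acid, (2E)-2-methylbut-2-enoic acid | C/C=C(\C)C(=O)O | starting material
12 | 2,3-dibromoprop-1-ene | C=C(Br)CBr | starting material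
13 | 2-bromoprop-2-en-1-yl (2E)-2-methylbut-2-enoate | C=C(Br)COC(=O)/C(C)=C/C | intermediate
14 | dichloro(3-{[(2E)-2-methylbut-2-enoyl]oxy}prop-1-en-2-yl)chromium | C=C([Cr](Cl)Cl)COC(=O)/C(C)=C/C | intermediate
15 | racemic (6Z)-8-[(TBS)oxy]-3-hydroxy-6-methyl-2-methylideneoct-6-en-1-yl (2E)-2-methylbut-2-enoate | C=C(COC(=O)/C(C)=C/C)C(O)CC/C(C)=C\CO[Si](C)(C)C(C)(C)C | intermediate
16 | racemic (6Z)-8-[(TBS)oxy]-3-[(methoxycarbonyl)oxy]-6-methyl-2-methylideneoct-6-en-1-yl (2E)-2-methylbut-2-enoate | C=C(COC(=O)/C(C)=C/C)C(OC(=O)OC)CC/C(C)=C\CO[Si](C)(C)C(C)(C)C | intermediate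
17 | (2Z,6Z)-8-[(TBS)oxy]-2-{[(2S)-4-{[(TBS)oxy]methyl}-5-oxo-2,5-dihydrofuran-2-yl]methyl}-6-methylocta-2,6-dien-1-yl (2E)-2-methylbut-2-enoate | O=C1O[C@@H](C/C(COC(=O)/C(C)=C/C)=C/CC/C(C)=C\CO[Si](C)(C)C(C)(C)C)C=C1CO[Si](C)(C)C(C)(C)C | intermediate
18 | (2Z,6Z)-8-hydroxy-2-{[(2S)-4-(hydroxymethyl)-5-oxo-2,5-dihydrofuran-2-yl]methyl}-6-methylocta-2,6-dien-1-yl (2E)-2-methylbut-2-enoate | O=C1O[C@@H](C/C(COC(=O)/C(C)=C/C)=C/CC/C(C)=C\CO)C=C1CO | intermediate
19 | (2Z,6Z)-2-{[(2S)-4-(hydroxymethyl)-5-oxo-2,5-dihydrofuran-2-yl]methyl}-6-methyl-8-oxoocta-2,6-dien-1-yl (2E)-2-methylbut-2-enoate | O=C1O[C@@H](C/C(COC(=O)/C(C)=C/C)=C/CC/C(C)=C\C=O)C=C1CO | intermediate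
20 | (2Z,6Z)-2-{[(2S)-4-{[(methylsulfonyl)oxy]methyl}-5-oxo-2,5-dihydrofuran-2-yl]methyl}-6-methyl-8-oxoocta-2,6-dien-1-yl (2E)-2-methylbut-2-enoate | O=C1O[C@@H](C/C(COC(=O)/C(C)=C/C)=C/CC/C(C)=C\C=O)C=C1COS(C)(=O)=O | intermediate
21 | (2Z,6Z)-2-{[(2S)-4-(bromomethyl)-5-oxo-2,5-dihydrofuran-2-yl]methyl}-6-methyl-8-oxoocta-2,6-dien-1-yl (2E)-2-methylbut-2-enoate | O=C1O[C@@H](C/C(COC(=O)/C(C)=C/C)=C/CC/C(C)=C\C=O)C=C1CBr | intermediate
22 | allylchromium dichloride from 21 (CrCl2 unit in place of Br on the butenolide CH2) | O=C1O[C@@H](C/C(COC(=O)/C(C)=C/C)=C/CC/C(C)=C\C=O)C=C1C[Cr](Cl)Cl | intermediate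
23 | [(3aS,4R,5Z,9Z,11aS)-4-hydroxy-6-methyl-3-methylidene-2-oxo-2,3,3a,4,7,8,11,11a-octahydrocyclodeca[b]furan-10-yl]methyl (2E)-2-methylbut-2-enoate; germacrane labels (6R,7S,8S), C9/C2 trans across C1=C10, C3/C6 cis across C4=C5 | C=C1C(=O)O[C@H]2C/C(COC(=O)/C(C)=C/C)=C/CC/C(C)=C\[C@@H](O)[C@H]12 | intermediate
24 | CNP0116446.1, (4S,5R,6S,7S,8S)-4,5-epoxy-6-hydroxy-14-[(2E)-2-methylbut-2-enoyloxy]germacra-1(10),11(13)-dien-12,8-olide (cis-oxirane trans to 6-OH, trans-fused lactone) | C=C1C(=O)O[C@H]2C/C(COC(=O)/C(C)=C/C)=C/CC[C@]3(C)O[C@@H]3[C@@H](O)[C@H]12 | target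

**Step count and risks**

Total step count: 14. Longest linear sequence: 10 steps (7 → 24 through steps 4, 5, 7, 8, 9, 10, 11, 12, 13, 14).

Steps most likely to fail:

Step 9 (regiochemistry, alkene geometry and enantioselectivity of the dearomative allylation; the ligand enantiomer that gives (S)-C8 must be confirmed by experiment). Fallback: set C8 by auxiliary-controlled enolate alkylation and build the butenolide by ring-closing metathesis. It sets out from 15 and comes back at 17. PBr3/pyridine (SN2′) converts 15 into the linear allylic bromide F1. The sodium enolate of (4R)-4-benzyl-3-{[(4-methoxybenzyl)oxy]acetyl}oxazolidin-2-one (NaN(SiMe3)2, THF, −78 °C) is alkylated by F1 to give the (2S)-N-acyloxazolidinone F2. LiBH4 removes the auxiliary to give the primary alcohol F3, Dess–Martin periodinane gives the α-alkoxy aldehyde F4, and Ph3P=CH2 gives the terminal alkene F5. DDQ removes the 4-methoxybenzyl group to give the (S)-allylic alcohol F6. Esterification with 2-{[(TBS)oxy]methyl}prop-2-enoic acid (DCC, DMAP) gives the acrylate ester F7, and second-generation Grubbs catalyst closes the butenolide to 17.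

Step 13 (ten-membered ring closure in competition with oligomerisation; C6/C7 diastereocontrol; possible acyl migration to the 6,12-lactone). Fallback: form C6–C7 bimolecularly and close the ring at C4=C5 by metathesis. It sets out from 13 and comes back at 23. Nozaki–Hiyama–Kishi coupling of 13 with commercial 4-methylpent-4-enal gives the allylic alcohol F8, and ClCO2Me/pyridine gives the methyl carbonate F9. The palladium-catalysed allylation of 6 (conditions of step 9) gives the butenolide F10. HF·pyridine gives the hydroxymethyl butenolide F11 and CBr4/PPh3 gives the bromomethyl butenolide F12. Indium metal in THF–H2O with acrolein gives the trans-lactone triene F13 (anti adduct through the chair transition state). Second-generation Grubbs catalyst then joins the isopropenyl and vinyl groups (cis alkene favoured in the ten-membered ring) to give 23.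

Step 14 (competing epoxidation of the strained C1=C10 alkene, or attack on the wrong face). Fallback: install the oxirane before ring closure under reagent control. It sets out from 18 and comes back at 24. Sharpless epoxidation of 18 (Ti(OiPr)4, D-(−)-diethyl tartrate, tBuOOH, CH2Cl2, −20 °C) acts only on the electron-rich (Z)-allylic alcohol and gives the (4S,5R)-epoxy diol F14. NBS/Me2S (Corey–Kim conditions, selective for the allylic hydroxyl) gives the epoxy bromide F15 and Dess–Martin periodinane gives the epoxy aldehyde F16. CrCl2-mediated cyclisation as in step 13 gives 24 directly; the 5,6-threo relationship then depends on chelation of the metal by the oxirane and aldehyde oxygens.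

**Further compounds**

F1 | step 9 | (2E,6Z)-2-(bromomethyl)-8-[(TBS)oxy]-6-methylocta-2,6-dien-1-yl (2E)-2-methylbut-2-enoate | BrC/C(COC(=O)/C(C)=C/C)=C/CC/C(C)=C\CO[Si](C)(C)C(C)(C)C
F2 | step 9 | (4R)-4-benzyl-3-[(2S,4Z,8Z)-10-[(TBS)oxy]-2-[(4-methoxybenzyl)oxy]-8-methyl-4-({[(2E)-2-methylbut-2-enoyl]oxy}methyl)deca-4,8-dienoyl]-1,3-oxazolidin-2-one | O=C1OC[C@@H](Cc2ccccc2)N1C(=O)[C@@H](OCc3ccc(OC)cc3)C/C(COC(=O)/C(C)=C/C)=C/CC/C(C)=C\CO[Si](C)(C)C(C)(C)C
F3 | step 9 | (2Z,6Z)-8-[(TBS)oxy]-2-{(2S)-3-hydroxy-2-[(4-methoxybenzyl)oxy]propyl}-6-methylocta-2,6-dien-1-yl (2E)-2-methylbut-2-enoate | OC[C@@H](OCc1ccc(OC)cc1)C/C(COC(=O)/C(C)=C/C)=C/CC/C(C)=C\CO[Si](C)(C)C(C)(C)C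
F4 | step 9 | (2Z,6Z)-8-[(TBS)oxy]-2-{(2S)-2-[(4-methoxybenzyl)oxy]-3-oxopropyl}-6-methylocta-2,6-dien-1-yl (2E)-2-methylbut-2-enoate | O=C[C@@H](OCc1ccc(OC)cc1)C/C(COC(=O)/C(C)=C/C)=C/CC/C(C)=C\CO[Si](C)(C)C(C)(C)C
F5 | step 9 | (2Z,6Z)-8-[(TBS)oxy]-2-{(2S)-2-[(4-methoxybenzyl)oxy]but-3-en-1-yl}-6-methylocta-2,6-dien-1-yl (2E)-2-methylbut-2-enoate | C=C[C@@H](OCc1ccc(OC)cc1)C/C(COC(=O)/C(C)=C/C)=C/CC/C(C)=C\CO[Si](C)(C)C(C)(C)C
F6 | step 9 | (2Z,6Z)-8-[(TBS)oxy]-2-[(2S)-2-hydroxybut-3-en-1-yl]-6-methylocta-2,6-dien-1-yl (2E)-2-methylbut-2-enoate | C=C[C@@H](O)C/C(COC(=O)/C(C)=C/C)=C/CC/C(C)=C\CO[Si](C)(C)C(C)(C)C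
F7 | step 9 | (2Z,6Z)-8-[(TBS)oxy]-6-methyl-2-[(2S)-2-{[2-({[TBS]oxy}methyl)prop-2-enoyl]oxy}but-3-en-1-yl]octa-2,6-dien-1-yl (2E)-2-methylbut-2-enoate | C=C[C@@H](OC(=O)C(=C)CO[Si](C)(C)C(C)(C)C)C/C(COC(=O)/C(C)=C/C)=C/CC/C(C)=C\CO[Si](C)(C)C(C)(C)C
F8 | step 13 | racemic 3-hydroxy-6-methyl-2-methylidenehept-6-en-1-yl (2E)-2-methylbut-2-enoate | C=C(COC(=O)/C(C)=C/C)C(O)CCC(C)=C
F9 | step 13 | racemic 3-[(methoxycarbonyl)oxy]-6-methyl-2-methylidenehept-6-en-1-yl (2E)-2-methylbut-2-enoate | C=C(COC(=O)/C(C)=C/C)C(OC(=O)OC)CCC(C)=C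
F10 | step 13 | (2Z)-2-{[(2S)-4-{[(TBS)oxy]methyl}-5-oxo-2,5-dihydrofuran-2-yl]methyl}-6-methylhepta-2,6-dien-1-yl (2E)-2-methylbut-2-enoate | O=C1O[C@@H](C/C(COC(=O)/C(C)=C/C)=C/CCC(C)=C)C=C1CO[Si](C)(C)C(C)(C)C
F11 | step 13 | (2Z)-2-{[(2S)-4-(hydroxymethyl)-5-oxo-2,5-dihydrofuran-2-yl]methyl}-6-methylhepta-2,6-dien-1-yl (2E)-2-methylbut-2-enoate | O=C1O[C@@H](C/C(COC(=O)/C(C)=C/C)=C/CCC(C)=C)C=C1CO
F12 | step 13 | (2Z)-2-{[(2S)-4-(bromomethyl)-5-oxo-2,5-dihydrofuran-2-yl]methyl}-6-methylhepta-2,6-dien-1-yl (2E)-2-methylbut-2-enoate | O=C1O[C@@H](C/C(COC(=O)/C(C)=C/C)=C/CCC(C)=C)C=C1CBr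
F13 | step 13 | (2Z)-2-({(2S,3S)-3-[(1R)-1-hydroxyprop-2-en-1-yl]-4-methylidene-5-oxooxolan-2-yl}methyl)-6-methylhepta-2,6-dien-1-yl (2E)-2-methylbut-2-enoate | C=C1C(=O)O[C@@H](C/C(COC(=O)/C(C)=C/C)=C/CCC(C)=C)[C@@H]1[C@H](O)C=C
F14 | step 14 | (2Z)-2-{[(2S)-4-(hydroxymethyl)-5-oxo-2,5-dihydrofuran-2-yl]methyl}-5-[(2S,3R)-3-(hydroxymethyl)-2-methyloxiran-2-yl]pent-2-en-1-yl (2E)-2-methylbut-2-enoate | O=C1O[C@@H](C/C(COC(=O)/C(C)=C/C)=C/CC[C@]2(C)O[C@@H]2CO)C=C1CO
F15 | step 14 | (2Z)-2-{[(2S)-4-(bromomethyl)-5-oxo-2,5-dihydrofuran-2-yl]methyl}-5-[(2S,3R)-3-(hydroxymethyl)-2-methyloxiran-2-yl]pent-2-en-1-yl (2E)-2-methylbut-2-enoate | O=C1O[C@@H](C/C(COC(=O)/C(C)=C/C)=C/CC[C@]2(C)O[C@@H]2CO)C=C1CBr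
F16 | step 14 | (2Z)-2-{[(2S)-4-(bromomethyl)-5-oxo-2,5-dihydrofuran-2-yl]methyl}-5-[(2S,3S)-3-formyl-2-methyloxiran-2-yl]pent-2-en-1-yl (2E)-2-methylbut-2-enoate | O=C1O[C@@H](C/C(COC(=O)/C(C)=C/C)=C/CC[C@]2(C)O[C@@H]2C=O)C=C1CBr
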